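**Strategy.** The target is cut at the C12'–C13' single bond between the C11'=C12' alkene and the methyl-branched C13'=C14' alkene. In the key step a C24 polyenyne carrying ring A (C4 hydroxyl) and ending in a methyl-capped C13'≡C14' alkyne is hydrozirconated, transferred to zinc and coupled under palladium catalysis with the C16 trienyl iodide of ring B: one operation forms C12'–C13' and the (E)-trisubstituted C13'=C14' alkene. The step exploits the C20' methyl branch (it steers zirconium to C13') and the near-symmetry of the molecule: rings A and B share the (5S,6S)-4-oxo pattern, so one C16 iodide is used twice around a C8 enediyne core (C13 to C13').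

Key step: step 9

Remark: carotenoid numbering is used (ring A: C1–C6 with the C4 hydroxyl; ring B: C1'–C6' with the C4' ketone; C20' is the methyl on C13'); in the SMILES of zirconocene species the cyclopentadienyl ligands are drawn as sigma-bonded C5H5 groups.

**Step 1**
Reactants: 1 (E)-3-methylpent-2-en-4-yn-1-ol
Product: 2 triethyl{[(E)-3-methylpent-2-en-4-yn-1-yl]oxy}silane
Conditions: TESCl, imidazole, CH2Cl2, 0 °C to rt
Reagents that add atoms: chlorotriethylsilane, CC[Si](Cl)(CC)CC
Why: Standard silylation of a primary allylic alcohol, which masks the hydroxyl for the hydrozirconation and the methyllithium step; no stereocentre is involved.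

**Step 2**
Reactants: 2 triethyl{[(E)-3-methylpent-2-en-4-yn-1-yl]oxy}silane; 3 4,4-dimethylcyclohex-2-en-1-one
Product: 5 {[(3S)-4,4-dimethyl-3-[(1E,3E)-3-methyl-5-(triethylsilyloxy)penta-1,3-dien-1-yl]cyclohex-1-en-1-yl]oxy}trimethylsilane, via alkenylzirconocene 4 (not isolated)
Conditions: Cp2Zr(H)Cl, THF, rt; then 3, [Rh(cod)(MeCN)2]BF4 (5 mol %), (R)-BINAP (6 mol %), TMSCl, THF, rt
Reagents that add atoms: chlorotrimethylsilane, C[Si](C)(C)Cl
Why: Rhodium-catalysed asymmetric 1,4-addition of an alkenylzirconocene (Hayashi-type conjugate addition) with silyl trapping of the enolate: the (R)-BINAP–rhodium alkenyl should add to the enone face that gives the required C6 configuration (by analogy with the established sense for cyclohex-2-en-1-one), and the silyl enol ether fixes the enolate regiochemistry towards C5.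

**Step 3**
Reactants: 5 the trimethylsilyl enol ether
Product: 8 (2S,3S)-3-[(1E,3E)-5-hydroxy-3-methylpenta-1,3-dien-1-yl]-2,4,4-trimethylcyclohexan-1-one, via lithium enolate 6 (not isolated), via triethylsilyl ether ketone 7 (not isolated)
Conditions: MeLi, THF, 0 °C; MeI, −78 to −20 °C; then 1 M aq HCl, THF, 0 °C
Reagents that add atoms: iodomethane, CI
Why: Regiospecific enolate alkylation: methyllithium cleaves the silyl enol ether to lithium enolate 6 with the double bond fixed towards C5, iodomethane attacks anti to the C6 dienyl group to set the trans (5S) methyl (also the thermodynamic diequatorial arrangement, so any cis epimer can be equilibrated with base), and dilute acid removes the triethylsilyl ether.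

**Step 4**
Reactants: 8 the hydroxy ketone
Product: 9 (2E,4E)-3-methyl-5-[(1S,2S)-2,6,6-trimethyl-3-oxocyclohexyl]penta-2,4-dienal
Conditions: MnO2 (activated, excess), CH2Cl2, rt
Reagents that add atoms: none
Why: Chemoselective MnO2 oxidation of the allylic alcohol to the dienal; the saturated ketone and both stereocentres are untouched.

**Step 5**
Reactants: 9 the keto dienal
Product: 10 (2S,3S)-3-[(1E,3E,5E)-6-iodo-3-methylhexa-1,3,5-trien-1-yl]-2,4,4-trimethylcyclohexan-1-one
Conditions: CrCl2 (6 equiv), CHI3 (2 equiv), THF/1,4-dioxane, 0 °C to rt, dark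
Reagents that add atoms: iodoform, IC(I)I
Why: Takai olefination, which homologates the aldehyde (not the ketone) by one carbon to the (E)-alkenyl iodide through a gem-dichromium species and anti elimination.

**Step 6**
Reactants: 11 (E)-1,2-dichloroethene; 12 propyne (3 equiv)
Product: 13 (E)-oct-4-ene-2,6-diyne
Conditions: Pd(PPh3)4 (5 mol %), CuI (10 mol %), n-BuNH2, THF, rt, sealed vessel
Reagents that add atoms: none
Why: Twofold Sonogashira coupling with retention of the (E)-alkene geometry gives the C8 core in which C13 and C13' are still alkyne carbons.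

**Step 7**
Reactants: 13 (E)-oct-4-ene-2,6-diyne (4 equiv); 10 the C16 keto iodide
Product: 16 (2S,3S)-3-[(1E,3E,5E,7E,9E)-3,7-dimethyltrideca-1,3,5,7,9-pentaen-11-yn-1-yl]-2,4,4-trimethylcyclohexan-1-one, via dienynylzirconocene 14 (not isolated), via dienynylzinc chloride 15 (not isolated)
Conditions: Cp2Zr(H)Cl (1.2 equiv relative to 10), THF, rt, dark; ZnCl2, 0 °C; then 10, Pd(PPh3)4 (5 mol %), rt
Reagents that add atoms: none
Why: Hydrozirconation/Negishi coupling: with 13 in excess one alkyne is hydrozirconated syn with zirconium at the methyl-bearing carbon, zinc relays the alkenyl group to palladium and C12–C13 forms with retention, while the ketone of 10 meets no Zr–H because the hydride is the limiting reagent.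

**Step 8**
Reactants: 16 the C24 keto pentaenyne
Product: 17 (1S,2S,3S)-3-[(1E,3E,5E,7E,9E)-3,7-dimethyltrideca-1,3,5,7,9-pentaen-11-yn-1-yl]-2,4,4-trimethylcyclohexan-1-ol
Conditions: NaBH4, CeCl3·7H2O, MeOH/THF, −78 °C
Reagents that add atoms: none
Why: Luche-type hydride reduction: axial delivery of hydride to the cyclohexanone (no axial substituent on C2 or C6 blocks it) gives the all-equatorial (4S) alcohol, the existing C5 and C6 centres controlling the new one.

**Step 9**
Reactants: 17 the C24 hydroxy pentaenyne; 10 the C16 keto iodide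
Product: 20 (all-E)-(4S,5S,6S,5'S,6'S)-4-hydroxy-5,6,5',6'-tetrahydro-β,β-caroten-4'-one, via zirconated alkoxide 18 (not isolated), via alkenylzinc chloride 19 (not isolated)
Conditions: Cp2Zr(H)Cl (2.0 equiv per 17), THF, rt, dark; ZnCl2, 0 °C; then 10, Pd(PPh3)4 (5 mol %), THF, rt; pH 7 buffer
Reagents that add atoms: none
Why: Cp2Zr(H)Cl first turns the C4 hydroxyl of 17 into its zirconocene alkoxide (masking it in the flask) and then adds syn across the C13'≡C14' alkyne with zirconium at the methyl-bearing C13' to give 18; ZnCl2 transfers the alkenyl group to zinc (19), and oxidative addition of 10 to zerovalent palladium, transmetalation and reductive elimination form C12'–C13' with retention at both alkenyl carbons. The closest known reaction type is the hydrozirconation/Negishi coupling of methyl-capped alkynes with (E)-alkenyl iodides. No ring is closed and no stereocentre is created; the stereochemical element set here is the (E)-C13'=C14' geometry, which follows from the syn hydrometalation, while the (E)-C11'=C12' geometry is carried over from 10. The step needs regioselectivity (zirconium at C13', not C14'), which the size difference between the C20' methyl and the pentaenyl substituent should secure, and chemoselectivity for the alkyne over the internal di- and trisubstituted alkenes of the polyene, which react far more slowly with Cp2Zr(H)Cl. The ketone of 10 is safe because it enters only after all Zr–H has been consumed, and its C5' centre already has the thermodynamically preferred trans arrangement.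

**Compound list**
1 | (E)-3-methylpent-2-en-4-yn-1-ol | C#C/C(C)=C/CO | starting material
2 | triethyl{[(E)-3-methylpent-2-en-4-yn-1-yl]oxy}silane | C#C/C(C)=C/CO[Si](CC)(CC)CC | intermediate
3 | 4,4-dimethylcyclohex-2-en-1-one | O=C1C=CC(C)(C)CC1 | starting material
4 | chlorobis(cyclopentadienyl)[(1E,3E)-3-methyl-5-(triethylsilyloxy)penta-1,3-dien-1-yl]zirconium | Cl[Zr](C1C=CC=C1)(C1C=CC=C1)/C=C/C(C)=C/CO[Si](CC)(CC)CC | intermediate (not isolated)
5 | {[(3S)-4,4-dimethyl-3-[(1E,3E)-3-methyl-5-(triethylsilyloxy)penta-1,3-dien-1-yl]cyclohex-1-en-1-yl]oxy}trimethylsilane | CC[Si](CC)(CC)OC/C=C(C)/C=C/[C@H]1C=C(O[Si](C)(C)C)CCC1(C)C | intermediate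
6 | lithium (3S)-4,4-dimethyl-3-[(1E,3E)-3-methyl-5-(triethylsilyloxy)penta-1,3-dien-1-yl]cyclohex-1-en-1-olate | CC[Si](CC)(CC)OC/C=C(C)/C=C/[C@H]1C=C(O[Li])CCC1(C)C | intermediate (not isolated)
7 | (2S,3S)-2,4,4-trimethyl-3-[(1E,3E)-3-methyl-5-(triethylsilyloxy)penta-1,3-dien-1-yl]cyclohexan-1-one | CC[Si](CC)(CC)OC/C=C(C)/C=C/[C@H]1[C@H](C)C(=O)CCC1(C)C | intermediate (not isolated)
8 | (2S,3S)-3-[(1E,3E)-5-hydroxy-3-methylpenta-1,3-dien-1-yl]-2,4,4-trimethylcyclohexan-1-one | OC/C=C(C)/C=C/[C@H]1[C@H](C)C(=O)CCC1(C)C | intermediate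
9 | (2E,4E)-3-methyl-5-[(1S,2S)-2,6,6-trimethyl-3-oxocyclohexyl]penta-2,4-dienal | O=C/C=C(C)/C=C/[C@H]1[C@H](C)C(=O)CCC1(C)C | intermediate
10 | (2S,3S)-3-[(1E,3E,5E)-6-iodo-3-methylhexa-1,3,5-trien-1-yl]-2,4,4-trimethylcyclohexan-1-one (C16 iodide, used in steps 7 and 9) | I/C=C/C=C(C)/C=C/[C@H]1[C@H](C)C(=O)CCC1(C)C | intermediate
11 | (E)-1,2-dichloroethene | Cl/C=C/Cl | starting material
12 | propyne | CC#C | starting material
13 | (E)-oct-4-ene-2,6-diyne | CC#C/C=C/C#CC | intermediate
14 | chlorobis(cyclopentadienyl)[(2E,4E)-octa-2,4-dien-6-yn-2-yl]zirconium | C/C(=C\C=C\C#CC)[Zr](Cl)(C1C=CC=C1)C1C=CC=C1 | intermediate (not isolated)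
15 | chloro[(2E,4E)-octa-2,4-dien-6-yn-2-yl]zinc | C/C(=C\C=C\C#CC)[Zn]Cl | intermediate (not isolated)
16 | (2S,3S)-3-[(1E,3E,5E,7E,9E)-3,7-dimethyltrideca-1,3,5,7,9-pentaen-11-yn-1-yl]-2,4,4-trimethylcyclohexan-1-one | CC#C/C=C/C=C(C)/C=C/C=C(C)/C=C/[C@H]1[C@H](C)C(=O)CCC1(C)C | intermediate
17 | (1S,2S,3S)-3-[(1E,3E,5E,7E,9E)-3,7-dimethyltrideca-1,3,5,7,9-pentaen-11-yn-1-yl]-2,4,4-trimethylcyclohexan-1-ol | CC#C/C=C/C=C(C)/C=C/C=C(C)/C=C/[C@H]1[C@H](C)[C@@H](O)CCC1(C)C | intermediate
18 | zirconocene alkoxide of 17 carrying a second chlorozirconocene on C13' (new 13'E alkene) | C/C(=C\C=C\C=C(C)\C=C\C=C(C)\C=C\[C@H]1[C@H](C)[C@@H](O[Zr](Cl)(C2C=CC=C2)C2C=CC=C2)CCC1(C)C)[Zr](Cl)(C1C=CC=C1)C1C=CC=C1 | intermediate (not isolated)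
19 | the corresponding C13' alkenylzinc chloride (zirconocene alkoxide retained on O4) | C/C(=C\C=C\C=C(C)\C=C\C=C(C)\C=C\[C@H]1[C@H](C)[C@@H](O[Zr](Cl)(C2C=CC=C2)C2C=CC=C2)CCC1(C)C)[Zn]Cl | intermediate (not isolated)
20 | (all-E)-(4S,5S,6S,5'S,6'S)-4-hydroxy-5,6,5',6'-tetrahydro-β,β-caroten-4'-one | CC(/C=C/C=C(C)/C=C/[C@H]1[C@H](C)[C@@H](O)CCC1(C)C)=C\C=C\C=C(C)\C=C\C=C(C)\C=C\[C@H]1[C@H](C)C(=O)CCC1(C)C | target

**Step count.** Total: 9 steps. Longest linear sequence: 8 steps (steps 1, 2, 3, 4, 5, 7, 8, 9); step 6 is the one-step side branch.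

**Steps most likely to fail**

Step 9 (key step). Hydride may add the other way round across the alkyne (zirconium on C14') once the alkyne carries a pentaenyl group, Zr–H may slowly attack the polyene, or the polyenyl metal may isomerise before it couples. The fallback sets out from 13 and 9 and comes back at 20. Double hydrozirconation of 13 with excess Cp2Zr(H)Cl under equilibrating conditions (THF, 40 °C) and iodinolysis would give (2E,4E,6E)-2,7-diiodoocta-2,4,6-triene F1, which can be freed of regioisomers before any polyene exists. Chromium-mediated stannyl olefination of 9 (Bu3SnCHBr2, CrCl2, LiI, THF/DMF) would give (2S,3S)-2,4,4-trimethyl-3-[(1E,3E,5E)-3-methyl-6-(tributylstannyl)hexa-1,3,5-trien-1-yl]cyclohexan-1-one F2. Stille coupling of F2 with a threefold excess of F1 (Pd2(dba)3, AsPh3, NMP) would give the C24 keto iodide (2S,3S)-3-[(1E,3E,5E,7E,9E,11E)-12-iodo-3,7-dimethyltrideca-1,3,5,7,9,11-hexaen-1-yl]-2,4,4-trimethylcyclohexan-1-one F3. NaBH4/CeCl3·7H2O reduction would give the corresponding (1S,2S,3S)-cyclohexanol, the C24 hydroxy iodide F4, and a second Stille coupling of F4 with F2 would form C12'–C13' and give 20.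

Step 7. Zr–H may add to both alkynes of 13 (a symmetrical C40 by-product after double coupling), and regiocontrol may be incomplete because no excess hydride is present to equilibrate the alkenylzirconocenes. The fallback sets out from 13 and 9 and comes back at 16. Hydrozirconation of excess 13 followed by iodine would give (2E,4E)-2-iodoocta-2,4-dien-6-yne F5, which is purified as a stable electrophile. Aldehyde 9 would be converted as above into the C16 trienylstannane (2S,3S)-2,4,4-trimethyl-3-[(1E,3E,5E)-3-methyl-6-(tributylstannyl)hexa-1,3,5-trien-1-yl]cyclohexan-1-one F6. Stille coupling of F5 with F6 (Pd2(dba)3, AsPh3, NMP) would give 16.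

Step 2. Insertion of the hindered enone (β-carbon next to the quaternary centre) into the rhodium–alkenyl bond may be slow, so that unselective background addition erodes facial selectivity, and the silyl enol ether may be partly hydrolysed on isolation. The fallback sets out from 2 and 3 and comes back at 7, which the aqueous HCl of step 3 converts into 8. Hydroboration of 2 with pinacolborane (Cp2Zr(H)Cl cat., Et3N) would give triethyl{[(2E,4E)-3-methyl-5-(4,4,5,5-tetramethyl-1,3,2-dioxaborolan-2-yl)penta-2,4-dien-1-yl]oxy}silane F7. Dehydrogenation of 3 with DDQ would give 4,4-dimethylcyclohexa-2,5-dien-1-one F8. Hayashi–Miyaura addition of F7 to F8 ([Rh(OH)(cod)]2, (R)-BINAP, KOH, dioxane/H2O) would give (5R)-4,4-dimethyl-5-[(1E,3E)-3-methyl-5-(triethylsilyloxy)penta-1,3-dien-1-yl]cyclohex-2-en-1-one F9. Because only C6 of F9 can enolise, LiN(iPr)2 then MeI would give (5S,6S)-4,4,6-trimethyl-5-[(1E,3E)-3-methyl-5-(triethylsilyloxy)penta-1,3-dien-1-yl]cyclohex-2-en-1-one F10 with the methyl trans to the dienyl group. Conjugate reduction of the remaining enone with [(Ph3P)CuH]6 would give 7.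

Further compounds
F1 | step 9 | (2E,4E,6E)-2,7-diiodoocta-2,4,6-triene | C/C(I)=C\C=C\C=C(/C)I
F2 | step 9 | (2S,3S)-2,4,4-trimethyl-3-[(1E,3E,5E)-3-methyl-6-(tributylstannyl)hexa-1,3,5-trien-1-yl]cyclohexan-1-one | CCCC[Sn](CCCC)(CCCC)/C=C/C=C(C)/C=C/[C@H]1[C@H](C)C(=O)CCC1(C)C
F3 | step 9 | (2S,3S)-3-[(1E,3E,5E,7E,9E,11E)-12-iodo-3,7-dimethyltrideca-1,3,5,7,9,11-hexaen-1-yl]-2,4,4-trimethylcyclohexan-1-one | C/C(I)=C\C=C\C=C(C)\C=C\C=C(C)\C=C\[C@H]1[C@H](C)C(=O)CCC1(C)C
F4 | step 9 | (1S,2S,3S)-3-[(1E,3E,5E,7E,9E,11E)-12-iodo-3,7-dimethyltrideca-1,3,5,7,9,11-hexaen-1-yl]-2,4,4-trimethylcyclohexan-1-ol | C/C(I)=C\C=C\C=C(C)\C=C\C=C(C)\C=C\[C@H]1[C@H](C)[C@@H](O)CCC1(C)C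
F5 | step 7 | (2E,4E)-2-iodoocta-2,4-dien-6-yne | C/C(I)=C\C=C\C#CC
F6 | step 7 | (2S,3S)-2,4,4-trimethyl-3-[(1E,3E,5E)-3-methyl-6-(tributylstannyl)hexa-1,3,5-trien-1-yl]cyclohexan-1-one | CCCC[Sn](CCCC)(CCCC)/C=C/C=C(C)/C=C/[C@H]1[C@H](C)C(=O)CCC1(C)C
F7 | step 2 | triethyl{[(2E,4E)-3-methyl-5-(4,4,5,5-tetramethyl-1,3,2-dioxaborolan-2-yl)penta-2,4-dien-1-yl]oxy}silane | CC[Si](CC)(CC)OC/C=C(C)/C=C/B1OC(C)(C)C(C)(C)O1
F8 | step 2 | 4,4-dimethylcyclohexa-2,5-dien-1-one | O=C1C=CC(C)(C)C=C1
F9 | step 2 | (5R)-4,4-dimethyl-5-[(1E,3E)-3-methyl-5-(triethylsilyloxy)penta-1,3-dien-1-yl]cyclohex-2-en-1-one | CC[Si](CC)(CC)OC/C=C(C)/C=C/[C@H]1CC(=O)C=CC1(C)C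
F10 | step 2 | (5S,6S)-4,4,6-trimethyl-5-[(1E,3E)-3-methyl-5-(triethylsilyloxy)penta-1,3-dien-1-yl]cyclohex-2-en-1-one | CC[Si](CC)(CC)OC/C=C(C)/C=C/[C@H]1[C@H](C)C(=O)C=CC1(C)C
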